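**Retrosynthetic overview**

1. Both rings are opened in one disconnection to a 4,5-dihydrofuran-3-yl glyoxylic acid. The pyranone C–O bond (O1–C8a) and the lactone C–O bond (O7–C8) form together in an acid-driven ring switch that consumes the dihydrofuran ring.
2. The C8a–C8 unit comes from oxalyl chloride, by C-acylation of the enol ether carbon (C4a–C8a bond).
3. The enol ether comes from a 5-lithio-2,3-dihydrofuran and (S)-1,2-epoxynonane (C3–C4 bond). The dihydrofuran comes from (R)-1,2-epoxydodecane, acetylide and an alkynol cycloisomerisation.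
4. Ring order: a temporary dihydrofuran ring first (step 2); in the last step the dihydropyranone ring, then the δ-lactone ring, in the same flask. Both stereocentres come from the epoxides, and no bond at either carbinol carbon is broken afterwards.

Assumption: (R)-1,2-epoxydodecane and (S)-1,2-epoxynonane are bought as single enantiomers; each is otherwise one hydrolytic kinetic resolution away from the cheap racemic epoxide.

**Step 1**
Reactants: 1 (R)-1,2-epoxydodecane; 2 lithium acetylide–ethylenediamine complex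
Product: 3 (4R)-tetradec-1-yn-4-ol
Conditions: 2 (1.5 equiv), DMSO, 0 °C → rt; then H2O
Reagents that add atoms: none
Why: Epoxide alkynylation, an SN2 opening at the unsubstituted epoxide carbon by the acetylide; the carbinol carbon is not a reacting centre, so (R) is carried over.

**Step 2**
Reactants: 3 (4R)-tetradec-1-yn-4-ol
Product: 4 (2R)-2-decyl-2,3-dihydrofuran
Conditions: Mo(CO)6 (25 mol%), Et3N, Et2O, hν (350 nm), rt
Reagents that add atoms: none
Why: McDonald-type alkynol cycloisomerisation through a molybdenum vinylidene: the hydroxyl adds to the terminal (carbene) carbon and protodemetalation gives the endocyclic enol ether, with the carbinol centre untouched.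

**Step 3**
Reactants: 4 (2R)-2-decyl-2,3-dihydrofuran; 5 (S)-1,2-epoxynonane
Product: 7 (2S)-1-[(5R)-5-decyl-4,5-dihydrofuran-2-yl]nonan-2-ol, via lithiated dihydrofuran 6 (not isolated)
Conditions: t-BuLi, THF, −78 → 0 °C; then 5, BF3·OEt2, −78 °C; aq. NaHCO3
Reagents that add atoms: none
Why: α-Lithiation of the cyclic enol ether at the O–CH= position, then BF3-assisted SN2 opening of the epoxide at its CH2 terminus by the vinyllithium; neither carbinol carbon reacts, so (R) from 1 and (S) from 5 are kept.

**Step 4**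
Reactants: 7 (2S)-1-[(5R)-5-decyl-4,5-dihydrofuran-2-yl]nonan-2-ol; 8 oxalyl chloride
Product: 13 (2S,6R)-6-decyl-2-heptyl-2,3,5,6-tetrahydropyrano[3,4-b]pyran-4,8-dione (CNP0087259.1), via silyl ether 9 (not isolated), via glyoxylyl chloride 10 (not isolated), via furyl keto acid 11 (not isolated), via pyranone hydroxy acid 12 (not isolated)
Conditions: TMSCl, 2,6-lutidine, CH2Cl2, 0 °C; (COCl)2, 0 °C → rt; evaporate; 1 M HCl/THF, rt; then TsOH·H2O (cat.), PhMe, 45–60 °C
Reagents that add atoms: water, O
Why: Proposed new method: the enol ether β-carbon of transiently silylated 9 is C-acylated by oxalyl chloride (known enol ether oxalylation) to give 10; aqueous acid then hydrolyses the acid chloride and the silyl ether, water adds at C2 of the protonated vinylogous ester 11 and the five-membered ring opens, the freed (S)-carbinol OH closes on the α-keto carbon and dehydrates to the six-membered vinylogous ester 12 (as in the cyclodehydration of δ-hydroxy-β-diketones to 2,3-dihydro-4-pyranones), and the released (R)-carbinol OH, now cis to the carboxyl across the tetrasubstituted C=C, lactonises and so drains the reversible 5-ring and 7-ring isomers into 13 without breaking a bond at either stereocentre; the closest known reaction type is the ring switching of 3-acyl-4,5-dihydrofurans by nucleophiles.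

**Compound list**

1 | (R)-1,2-epoxydodecane, (2R)-2-decyloxirane | CCCCCCCCCC[C@@H]1CO1 | starting material
2 | lithium acetylide–ethylenediamine complex | [Li]C#C.NCCN | starting material
3 | (4R)-tetradec-1-yn-4-ol | CCCCCCCCCC[C@@H](O)CC#C | intermediate
4 | (2R)-2-decyl-2,3-dihydrofuran | CCCCCCCCCC[C@@H]1CC=CO1 | intermediate
5 | (S)-1,2-epoxynonane, (2S)-2-heptyloxirane | CCCCCCC[C@H]1CO1 | starting material
6 | [(2R)-2-decyl-2,3-dihydrofuran-5-yl]lithium (not isolated) | CCCCCCCCCC[C@@H]1CC=C([Li])O1 | intermediate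
7 | (2S)-1-[(5R)-5-decyl-4,5-dihydrofuran-2-yl]nonan-2-ol | CCCCCCCCCC[C@@H]1CC=C(C[C@@H](O)CCCCCCC)O1 | intermediate
8 | oxalyl chloride | ClC(=O)C(=O)Cl | starting material
9 | [(2S)-1-[(5R)-5-decyl-4,5-dihydrofuran-2-yl]nonan-2-yl]oxy-trimethylsilane (not isolated) | CCCCCCCCCC[C@@H]1CC=C(C[C@@H](O[Si](C)(C)C)CCCCCCC)O1 | intermediate
10 | 2-[(5R)-5-decyl-2-[(2S)-2-(trimethylsilyloxy)nonyl]-4,5-dihydrofuran-3-yl]-2-oxoacetyl chloride (not isolated) | CCCCCCCCCC[C@@H]1CC(C(=O)C(=O)Cl)=C(C[C@@H](O[Si](C)(C)C)CCCCCCC)O1 | intermediate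
11 | 2-[(5R)-5-decyl-2-[(2S)-2-hydroxynonyl]-4,5-dihydrofuran-3-yl]-2-oxoacetic acid (not isolated) | CCCCCCCCCC[C@@H]1CC(C(=O)C(=O)O)=C(C[C@@H](O)CCCCCCC)O1 | intermediate
12 | (2S)-2-heptyl-5-[(2R)-2-hydroxydodecyl]-4-oxo-3,4-dihydro-2H-pyran-6-carboxylic acid (not isolated) | CCCCCCCCCC[C@@H](O)CC1=C(C(=O)O)O[C@@H](CCCCCCC)CC1=O | intermediate
13 | (2S,6R)-6-decyl-2-heptyl-2,3,5,6-tetrahydropyrano[3,4-b]pyran-4,8-dione; 2,3-dihydro-4-pyranone fused through its C5=C6 bond to a 5,6-dihydro-2-pyranone, heptyl on the pyranone O–CH, decyl on the lactone O–CH | CCCCCCCCCC[C@@H]1CC2=C(O[C@@H](CCCCCCC)CC2=O)C(=O)O1 | target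

**Totals**

Total step count: 4. Longest linear sequence: 4 (1 → 3 → 4 → 7 → 13).

**Three steps most likely to fail**

Step 4 (most likely). The one-pot may stop at the dihydrofuran keto acid 11 or at a seven-membered lactone, and prolonged acid could epimerise C2 by retro-oxa-Michael opening. The fallback builds the rings one at a time under kinetic control, setting out from 7 and coming back at 13. TBSCl and imidazole give the tert-butyldimethylsilyl ether F1. Oxalic acid in wet THF hydrolyses the enol ether to the open hydroxy ketone F2. Ethyl chlorooxoacetate and pyridine acylate the free (R)-alcohol to the mixed oxalate F3. LiHMDS (THF, −78 → 0 °C) then drives an oxalate-tethered Dieckmann condensation, in which only the C11 enolate can close a six-membered ring, to the 4-acyl-3-hydroxy-5,6-dihydropyran-2-one F4. Aqueous HF in MeCN removes the silyl group, and the freed (S)-alcohol cyclodehydrates onto C3 to give 13.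

Step 3. The lithiated enol ether may open the epoxide poorly, or BF3 may destroy the enol ether. The fallback makes the same C–C bond from an alkyne and builds the dihydrofuran last, setting out from 5 and coming back at 7; it also bypasses step 2. Compound 2 opens 5 to (4S)-undec-1-yn-4-ol F5. TESCl and imidazole give the triethylsilyl ether F6. n-BuLi, then BF3·OEt2 and epoxide 1, give the alkynol F7. Ph3PAuCl/AgOTf (cat.) effects 5-endo-dig addition of the only free hydroxyl to the alkyne, giving the dihydrofuran triethylsilyl ether F8. TBAF gives 7; F8 could also enter step 4 directly in place of 9.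

Step 2. The photochemical Mo cycloisomerisation may be incomplete on this long-chain alkynol, and 4 is acid-sensitive. The fallback reaches 4 through a lactol, setting out from 1 and coming back at 4. Allylmagnesium bromide with catalytic CuI opens 1 to (5R)-pentadec-1-en-5-ol F9. Ozonolysis (O3, CH2Cl2, −78 °C; PPh3) gives the lactol (5R)-5-decyltetrahydrofuran-2-ol F10. MsCl and Et3N dehydrate it to 4.

**Further compounds**

F1 | step 4 | tert-butyl-[(2S)-1-[(5R)-5-decyl-4,5-dihydrofuran-2-yl]nonan-2-yl]oxy-dimethylsilane | CCCCCCCCCC[C@@H]1CC=C(C[C@@H](O[Si](C)(C)C(C)(C)C)CCCCCCC)O1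
F2 | step 4 | (8S,13R)-8-(tert-butyldimethylsilyloxy)-13-hydroxytricosan-10-one | CCCCCCCCCC[C@@H](O)CCC(=O)C[C@@H](O[Si](C)(C)C(C)(C)C)CCCCCCC
F3 | step 4 | (8S,13R)-8-(tert-butyldimethylsilyloxy)-10-oxotricosan-13-yl ethyl oxalate | CCCCCCCCCC[C@@H](OC(=O)C(=O)OCC)CCC(=O)C[C@@H](O[Si](C)(C)C(C)(C)C)CCCCCCC
F4 | step 4 | (6R)-4-[(3S)-3-(tert-butyldimethylsilyloxy)decanoyl]-6-decyl-3-hydroxy-5,6-dihydro-2H-pyran-2-one | CCCCCCCCCC[C@@H]1CC(C(=O)C[C@@H](O[Si](C)(C)C(C)(C)C)CCCCCCC)=C(O)C(=O)O1
F5 | step 3 | (4S)-undec-1-yn-4-ol | CCCCCCC[C@H](O)CC#C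
F6 | step 3 | triethyl-[(4S)-undec-1-yn-4-yl]oxysilane | CCCCCCC[C@H](O[Si](CC)(CC)CC)CC#C
F7 | step 3 | (11R,16S)-16-(triethylsilyloxy)tricos-13-yn-11-ol | CCCCCCCCCC[C@@H](O)CC#CC[C@@H](O[Si](CC)(CC)CC)CCCCCCC
F8 | step 3 | [(2S)-1-[(5R)-5-decyl-4,5-dihydrofuran-2-yl]nonan-2-yl]oxy-triethylsilane | CCCCCCCCCC[C@@H]1CC=C(C[C@@H](O[Si](CC)(CC)CC)CCCCCCC)O1
F9 | step 2 | (5R)-pentadec-1-en-5-ol | CCCCCCCCCC[C@@H](O)CCC=C
F10 | step 2 | (5R)-5-decyltetrahydrofuran-2-ol (anomer mixture) | CCCCCCCCCC[C@@H]1CCC(O)O1
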